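A direct plan would keep a preformed ring A and close ring C on it. Fluoride would release benzyne A2 from silylaryl triflate A1 (3,5-bis(benzyloxy)-4-methoxy-2-(trimethylsilyl)phenyl triflate). The enolate of formylacetate A3 (methyl 3-hydroxy-2-(2,3,4-trimethoxyphenyl)acrylate) would add through oxygen, the aryl anion would close onto the ester to give dibenzyl isoflavone A4, and hydrogenolysis would finish. Its weakest steps would be:
- the aryne annulation, which has no precedent for a formylacetate and leaves O- versus C-arylation and premature protonation of the aryl anion unsecured;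
- the preparation of A1, about seven functional-group operations on ring A that add no skeletal complexity;
- the closing debenzylation, a protecting-group step that also exposes the C2–C3 double bond to reduction.

The new strategy exploits the acetate-type oxygenation of ring A: O1, 5-OH and 7-OH sit on alternate carbons (C8a, C5, C7), and the methoxy carbon C6 lies between two carbonyl-derived carbons. Ring C, already carrying ring B, is therefore made first as a 4-pyranone (a masked triketide), and ring A is folded onto it last. In one operation the lateral carbanion of pyranone ester 7 is acylated by methyl methoxyacetate (C7–C8 bond), the chain closes by Dieckmann condensation (C5–C6 bond) and aromatises to the free 5,7-dihydroxy-6-methoxy pattern, with no regiochemical choice. No aryne precursor, ambident-enolate arylation or protecting group is needed.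

Key step: step 4

Remark: the target has no stereocentre and no double-bond isomerism, so nothing stereochemical has to be set; atom labels C2–C8a refer to the chromone numbering of the target.

Step 1
Reactants: 1 2,3,4-trimethoxyphenylacetic acid
Product: 2 2,3,4-trimethoxyphenylacetyl chloride
Conditions: (COCl)2 (1.3 equiv), DMF (cat.), CH2Cl2, 0 °C to rt; concentrate
Reagents that add atoms: oxalyl chloride, O=C(Cl)C(=O)Cl
Why: Acid chloride formation with oxalyl chloride under DMF (Vilsmeier) catalysis, to which the aryl methyl ethers are inert.

Step 2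
Reactants: 2 2,3,4-trimethoxyphenylacetyl chloride; 3 methyl acetoacetate
Product: 4 methyl 2-acetyl-3-oxo-4-(2,3,4-trimethoxyphenyl)butanoate
Conditions: 3 (1.0 equiv), MgCl2 (1.0 equiv), pyridine (2.0 equiv), CH2Cl2, 0 °C; then 2 (1.0 equiv), 0 °C to rt; cold 1 M HCl
Reagents that add atoms: methyl acetoacetate, COC(=O)CC(C)=O
Why: Magnesium-mediated C-acylation of a β-keto ester, in which the chelated magnesium enolate of 3 is acylated on carbon and chelation of the more acidic tricarbonyl product should suppress O-acylation and a second acylation.

Step 3
Reactants: 4 methyl 2-acetyl-3-oxo-4-(2,3,4-trimethoxyphenyl)butanoate; 5 N,N-dimethylformamide dimethyl acetal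
Product: 7 methyl 2-methyl-4-oxo-5-(2,3,4-trimethoxyphenyl)-4H-pyran-3-carboxylate, via enaminone 6 (not isolated)
Conditions: Me2NCH(OMe)2 (1.2 equiv), toluene, 70 °C; evaporate; AcOH, 60 °C
Reagents that add atoms: N,N-dimethylformamide dimethyl acetal, COC(OC)N(C)C
Why: Aminomethylenation at the benzylic methylene (flanked by aryl and carbonyl, so more acidic than the acetyl methyl) should give enaminone 6, and acid-promoted addition of the acetyl enol oxygen to the enamine carbon with loss of dimethylamine closes the 4-pyranone, as in the known conversion of 2-acyl-1,3-dicarbonyl compounds into 3-acyl-4-pyranones.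

Step 4
Reactants: 7 methyl 2-methyl-4-oxo-5-(2,3,4-trimethoxyphenyl)-4H-pyran-3-carboxylate; 8 methyl methoxyacetate
Product: 11 5,7-dihydroxy-6-methoxy-3-(2,3,4-trimethoxyphenyl)-4H-chromen-4-one, via pyranyl ketone 9 (not isolated), via chromenetrione 10 (not isolated)
Conditions: LiN(i-Pr)2 (1.1 equiv), THF, −78 °C; 8 (1.2 equiv), −78 to 0 °C; then LiN(i-Pr)2 (2.5 equiv), −78 °C to rt; 1 M HCl
Reagents that add atoms: methyl methoxyacetate, COCC(=O)OC
Why: Proposed new method: lithium diisopropylamide removes a proton from the 2-methyl group of 7 (a vinylogous enolate stabilised by both C4=O and the ester), which is acylated by 8 in a crossed Claisen condensation to give ketone 9 as its enolate (C7–C8 bond); the second charge of base deprotonates the methoxy-bearing α′-carbon, and this terminal carbon of the 1,3-dianion attacks the neighbouring ester (Dieckmann condensation, C5–C6 bond) to give trione 10, whose double enolisation to the aromatic diphenoxide of 11 makes the sequence irreversible. The closest known reaction types are the condensation of lithiated ortho-toluates with esters and Dieckmann closure of the resulting 2-(2-oxoalkyl)benzoates to naphthalene-1,3-diols, the lateral acylation of 2-methyl-4-pyranones, and the Claisen folding of poly-β-carbonyl chains to phloroglucinols; their combination on a 4-pyranone-3-carboxylate to build ring A of a chromone has not been shown. Ring A is the only ring closed, by a 6-(enolendo)-exo-trig attack of C6 on the ester carbonyl, and no stereocentre results because C6 of 10 becomes sp2 on aromatisation. The step needs C- rather than O-cyclisation of the enolate of 9 and survival of the unsubstituted pyranone position (C2 of the chromone) toward nucleophiles: the dianion carries its highest charge density on the terminal carbon, the amide base is hindered, and every intermediate is anionic and therefore a poor Michael acceptor. Regiochemistry is fixed by connectivity, since the methoxy carbon lies between the two carbonyl carbons that become C5–OH and C7–OH, so the 8-methoxy isomer cannot form.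

**Compound list**

1 | 2,3,4-trimethoxyphenylacetic acid | COc1ccc(CC(=O)O)c(OC)c1OC | starting material
2 | 2,3,4-trimethoxyphenylacetyl chloride | COc1ccc(CC(=O)Cl)c(OC)c1OC | intermediate
3 | methyl acetoacetate | COC(=O)CC(C)=O | starting material
4 | methyl 2-acetyl-3-oxo-4-(2,3,4-trimethoxyphenyl)butanoate (keto form drawn; enolised, so the methine carbon is not a fixed stereocentre) | COC(=O)C(C(C)=O)C(=O)Cc1ccc(OC)c(OC)c1OC | intermediate
5 | N,N-dimethylformamide dimethyl acetal | COC(OC)N(C)C | starting material
6 | methyl (E)-2-acetyl-5-(dimethylamino)-3-oxo-4-(2,3,4-trimethoxyphenyl)pent-4-enoate (not isolated; E drawn, the push–pull double bond isomerises readily) | COC(=O)C(C(C)=O)C(=O)/C(=C/N(C)C)c1ccc(OC)c(OC)c1OC | intermediate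
7 | methyl 2-methyl-4-oxo-5-(2,3,4-trimethoxyphenyl)-4H-pyran-3-carboxylate | COC(=O)c1c(C)occ(-c2ccc(OC)c(OC)c2OC)c1=O | intermediate
8 | methyl methoxyacetate | COCC(=O)OC | starting material
9 | methyl 2-(3-methoxy-2-oxopropyl)-4-oxo-5-(2,3,4-trimethoxyphenyl)-4H-pyran-3-carboxylate (not isolated) | COCC(=O)Cc1occ(-c2ccc(OC)c(OC)c2OC)c(=O)c1C(=O)OC | intermediate
10 | 6-methoxy-3-(2,3,4-trimethoxyphenyl)-6H-chromene-4,5,7(8H)-trione (not isolated; keto tautomer of 11, C6 transient and racemic) | COc1ccc(-c2coc3c(c2=O)C(=O)C(OC)C(=O)C3)c(OC)c1OC | intermediate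
11 | 5,7-dihydroxy-6-methoxy-3-(2,3,4-trimethoxyphenyl)-4H-chromen-4-one | COc1ccc(-c2coc3cc(O)c(OC)c(O)c3c2=O)c(OC)c1OC | target

Total step count: 4. Longest linear sequence: 4 (1 → 2 → 4 → 7 → 11).

Steps most likely to fail:

1. Step 4 (proposed new method). The doubly stabilised lateral enolate may be acylated slowly or reversibly. The enolate of 9 may close through oxygen onto the ester to give a lactone instead of ring A. Base may add to the free pyranone position and open the ring. Fallback, known chemistry, setting out from 1 and returning at 11: Friedel–Crafts acylation of 2-methoxybenzene-1,3,5-triol (iretol) with acid 1 in BF3·OEt2 at 80 °C should give the deoxybenzoin 1-(2,4,6-trihydroxy-3-methoxyphenyl)-2-(2,3,4-trimethoxyphenyl)ethan-1-one F1. One-carbon cyclisation (BF3·OEt2, DMF, MsCl, 70 °C) would then give 11 together with its isomer 5,7-dihydroxy-8-methoxy-3-(2,3,4-trimethoxyphenyl)-4H-chromen-4-one F2, because either ortho-hydroxyl can close. The route is rejoined at 11 only after chromatographic separation, which is the price of this fallback.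

2. Step 3. Condensation may occur at the acetyl methyl instead of the benzylic methylene. The acidic enol may be O-methylated by the acetal. An acyl group may be lost by retro-Claisen cleavage. The activated 2-methyl group of the product may condense a second time. Fallback, setting out from 3 and returning at 7, with the aryl group introduced by cross-coupling instead of being carried through the ring closure: C-acylation of 3 with (E)-3-ethoxyacryloyl chloride (MgCl2, pyridine, CH2Cl2) should give methyl (E)-2-acetyl-5-ethoxy-3-oxopent-4-enoate F3. Acid (TFA, CH2Cl2) would close it, with loss of ethanol, to methyl 2-methyl-4-oxo-4H-pyran-3-carboxylate F4. Bromination at the only free nucleophilic ring position (Br2, then pyridine, CH2Cl2) would give methyl 5-bromo-2-methyl-4-oxo-4H-pyran-3-carboxylate F5. Suzuki–Miyaura coupling with (2,3,4-trimethoxyphenyl)boronic acid (Pd(PPh3)4, K3PO4, dioxane, 90 °C) would return to the route at 7.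

3. Step 2. Pyridine may convert the arylacetyl chloride into a ketene that dimerises. The enolate may be acylated on oxygen. The tricarbonyl product may lose an acyl group on work-up. Fallback, setting out from 2 and returning at 4, with the two acyl groups attached in the reverse order: acylation of Meldrum's acid with 2 (pyridine, CH2Cl2, 0 °C) should give 5-[1-hydroxy-2-(2,3,4-trimethoxyphenyl)ethylidene]-2,2-dimethyl-1,3-dioxane-4,6-dione F6. Methanolysis (MeOH, reflux, via the acylketene) would give methyl 3-oxo-4-(2,3,4-trimethoxyphenyl)butanoate F7. Magnesium-mediated C-acetylation with acetyl chloride (MgCl2, pyridine, CH2Cl2) would return to the route at 4.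

Further compounds
F1 | step 4 | 1-(2,4,6-trihydroxy-3-methoxyphenyl)-2-(2,3,4-trimethoxyphenyl)ethan-1-one | COc1ccc(CC(=O)c2c(O)cc(O)c(OC)c2O)c(OC)c1OC
F2 | step 4 | 5,7-dihydroxy-8-methoxy-3-(2,3,4-trimethoxyphenyl)-4H-chromen-4-one | COc1ccc(-c2coc3c(OC)c(O)cc(O)c3c2=O)c(OC)c1OC
F3 | step 3 | methyl (E)-2-acetyl-5-ethoxy-3-oxopent-4-enoate | CCO/C=C/C(=O)C(C(C)=O)C(=O)OC
F4 | step 3 | methyl 2-methyl-4-oxo-4H-pyran-3-carboxylate | COC(=O)c1c(C)occc1=O
F5 | step 3 | methyl 5-bromo-2-methyl-4-oxo-4H-pyran-3-carboxylate | COC(=O)c1c(C)occ(Br)c1=O
F6 | step 2 | 5-[1-hydroxy-2-(2,3,4-trimethoxyphenyl)ethylidene]-2,2-dimethyl-1,3-dioxane-4,6-dione | COc1ccc(CC(O)=C2C(=O)OC(C)(C)OC2=O)c(OC)c1OC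
F7 | step 2 | methyl 3-oxo-4-(2,3,4-trimethoxyphenyl)butanoate | COC(=O)CC(=O)Cc1ccc(OC)c(OC)c1OC
A1 | direct plan | 3,5-bis(benzyloxy)-4-methoxy-2-(trimethylsilyl)phenyl trifluoromethanesulfonate | COc1c(OCc2ccccc2)cc(OS(=O)(=O)C(F)(F)F)c([Si](C)(C)C)c1OCc1ccccc1
A2 | direct plan | 3,5-bis(benzyloxy)-4-methoxybenzyne | COC1=C(OCc2ccccc2)C#CC=C1OCc1ccccc1
A3 | direct plan | methyl (Z)-3-hydroxy-2-(2,3,4-trimethoxyphenyl)acrylate | COC(=O)/C(=C\O)c1ccc(OC)c(OC)c1OC
A4 | direct plan | 5,7-bis(benzyloxy)-6-methoxy-3-(2,3,4-trimethoxyphenyl)-4H-chromen-4-one | COc1ccc(-c2coc3cc(OCc4ccccc4)c(OC)c(OCc4ccccc4)c3c2=O)c(OC)c1OC
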